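**Plan**

- Feature: ring B (C5–C10, labdane numbering) is a cyclohexene whose C8 carries the C17 carboxyl. With the alkene placed at C6=C7, cutting C5–C10 and C8–C9 opens rings A and B together into a C5=C6–C7=C8–C17 dienoate and the E-C9=C10 alkene, joined by the C1–C4 chain and already bearing the whole C11–C16 side chain.
- Further cuts in the open chain: C5=C6 (olefination) and C1–C2 (enolate alkylation). This leaves geranyl isobutyrate, a C2–C5 methyl ketone and a phosphonocrotonate.
- Forward: oxidise and brominate the geranyl E-methyl group (C1), alkylate the ketone (C1–C2), unveil C5 and add C6–C8/C17, reduce C3=O, then close rings A and B in one thermal type 1 intramolecular Diels–Alder step. Finish by C3 deoxygenation, alkene shift to C7=C8 and ester cleavage.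
- Stereochemistry: the E alkene and the E,E diene give the C9/C10 and C5/C8 relative configuration; the anti chair transition state gives the trans fusion. The absolute sense is relayed from a 3S carbinol (Corey–Bakshi–Shibata reduction) that is deleted afterwards; C8 is erased by conjugation.

Key step: step 11

Assumption: geranyl isobutyrate is taken as the pure 2E isomer and 4-hydroxy-3,3-dimethylbutan-2-one as a purchasable ketone; labdane numbering (C1–C20) is used for all intermediates.

**Route**

Step 1
Reactants: 1 geranyl isobutyrate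
Product: 2 (2E,6E)-8-hydroxy-3,7-dimethylocta-2,6-dien-1-yl 2-methylpropanoate
Conditions: SeO2 (0.3 equiv), t-BuOOH (3 equiv), salicylic acid (0.1 equiv), CH2Cl2, 0 °C → rt
Reagents that add atoms: selenium dioxide, O=[Se]=O (catalytic oxygen carrier); tert-butyl hydroperoxide, CC(C)(C)OO
Why: Allylic oxidation by SeO2 (ene reaction, then [2,3]-sigmatropic shift) attacks the more electron-rich distal alkene at its E-methyl group, so the future C9=C10 alkene keeps the E geometry that the cycloaddition needs.

Step 2
Reactants: 2 (2E,6E)-8-hydroxy-3,7-dimethylocta-2,6-dien-1-yl 2-methylpropanoate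
Product: 3 (2E,6E)-8-bromo-3,7-dimethylocta-2,6-dien-1-yl 2-methylpropanoate
Conditions: CBr4, PPh3, CH2Cl2, −20 → 0 °C
Reagents that add atoms: carbon tetrabromide, BrC(Br)(Br)Br
Why: Appel reaction; bromide displaces the alkoxyphosphonium ion of the primary allylic alcohol at low temperature without allylic transposition or loss of alkene geometry.

Step 3
Reactants: 4 4-hydroxy-3,3-dimethylbutan-2-one
Product: 5 4-[(tert-butyldimethylsilyl)oxy]-3,3-dimethylbutan-2-one
Conditions: t-BuMe2SiCl, imidazole, CH2Cl2, rt
Reagents that add atoms: tert-butyldimethylsilyl chloride, CC(C)(C)[Si](C)(C)Cl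
Why: Silylation of the primary alcohol masks C5–OH so that the methyl group is the only acidic site for the enolate chemistry; the mild base avoids retro-aldol loss of formaldehyde.

Step 4
Reactants: 5 4-[(tert-butyldimethylsilyl)oxy]-3,3-dimethylbutan-2-one; 3 (2E,6E)-8-bromo-3,7-dimethylocta-2,6-dien-1-yl 2-methylpropanoate
Product: 7 (2E,6E)-12-[(tert-butyldimethylsilyl)oxy]-3,7,11,11-tetramethyl-10-oxododeca-2,6-dien-1-yl 2-methylpropanoate, via lithium enolate 6 (not isolated)
Conditions: LiN(iPr)2, THF, −78 °C; then 3 (0.8 equiv), DMPU, −78 → −30 °C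
Reagents that add atoms: none
Why: Kinetic enolate alkylation; the ketone can enolise only toward its methyl group (the other α-carbon is quaternary), and the lithium enolate displaces the primary allylic bromide by SN2 to form C1–C2 faster than it attacks the hindered isobutyrate.

Step 5
Reactants: 7 (2E,6E)-12-[(tert-butyldimethylsilyl)oxy]-3,7,11,11-tetramethyl-10-oxododeca-2,6-dien-1-yl 2-methylpropanoate
Product: 8 (2E,6E)-12-hydroxy-3,7,11,11-tetramethyl-10-oxododeca-2,6-dien-1-yl 2-methylpropanoate
Conditions: HF·pyridine, pyridine, THF, 0 °C → rt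
Reagents that add atoms: none
Why: Buffered HF cleaves the primary silyl ether without base, so the β-hydroxy ketone cannot undergo retro-aldol cleavage and the ester is untouched.

Step 6
Reactants: 8 (2E,6E)-12-hydroxy-3,7,11,11-tetramethyl-10-oxododeca-2,6-dien-1-yl 2-methylpropanoate
Product: 9 (2E,6E)-3,7,11,11-tetramethyl-10,12-dioxododeca-2,6-dien-1-yl 2-methylpropanoate
Conditions: Dess–Martin periodinane, CH2Cl2, rt
Reagents that add atoms: none
Why: Dess–Martin oxidation converts the neopentyl-type primary alcohol into the aldehyde under neutral conditions; the product cannot enolise between its two carbonyl groups because C4 is quaternary.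

Step 7
Reactants: 10 triethyl 4-phosphonocrotonate
Product: 11 (2E)-4-(diethoxyphosphoryl)but-2-enoic acid
Conditions: LiOH·H2O (1.05 equiv), THF/H2O, 0 °C → rt; then 1 M HCl
Reagents that add atoms: lithium hydroxide, [Li+].[OH-]
Why: Saponification; the carboxylic ethyl ester is hydrolysed far faster than the two phosphonate ethyl esters.

Step 8
Reactants: 11 (2E)-4-(diethoxyphosphoryl)but-2-enoic acid; 12 2-(trimethylsilyl)ethanol
Product: 13 2-(trimethylsilyl)ethyl (2E)-4-(diethoxyphosphoryl)but-2-enoate
Conditions: N,N'-dicyclohexylcarbodiimide, 4-(dimethylamino)pyridine (0.1 equiv), CH2Cl2, 0 °C → rt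
Reagents that add atoms: none
Why: Steglich esterification puts on the fluoride-labile ester that can later be removed without touching the isobutyrate.

Step 9
Reactants: 9 (2E,6E)-3,7,11,11-tetramethyl-10,12-dioxododeca-2,6-dien-1-yl 2-methylpropanoate; 13 2-(trimethylsilyl)ethyl (2E)-4-(diethoxyphosphoryl)but-2-enoate
Product: 15 2-(trimethylsilyl)ethyl (2E,4E,10E,14E)-6,6,10,14-tetramethyl-16-[(2-methylpropanoyl)oxy]-7-oxohexadeca-2,4,10,14-tetraenoate, via lithiated phosphonate 14 (not isolated)
Conditions: 13, LiN(SiMe3)2, THF, −78 °C; then 9, −78 → 0 °C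
Reagents that add atoms: none
Why: Vinylogous Horner–Wadsworth–Emmons olefination; the phosphonate carbanion adds to the aldehyde, which is far more reactive than the ketone flanked by the quaternary carbon, and loss of phosphate gives the new C5=C6 alkene with E geometry while the 2E alkene of the reagent is kept.

Step 10
Reactants: 15 2-(trimethylsilyl)ethyl (2E,4E,10E,14E)-6,6,10,14-tetramethyl-16-[(2-methylpropanoyl)oxy]-7-oxohexadeca-2,4,10,14-tetraenoate
Product: 16 2-(trimethylsilyl)ethyl (2E,4E,7S,10E,14E)-7-hydroxy-6,6,10,14-tetramethyl-16-[(2-methylpropanoyl)oxy]hexadeca-2,4,10,14-tetraenoate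
Conditions: (R)-1-methyl-3,3-diphenyltetrahydro-1H,3H-pyrrolo[1,2-c][1,3,2]oxazaborole (0.5 equiv), catecholborane, toluene, −40 → 0 °C; MeOH quench
Reagents that add atoms: none
Why: Corey–Bakshi–Shibata reduction; the ketone binds the oxazaborolidine boron with its tert-alkyl (C4) side away from the catalyst and hydride is delivered within the complex, so the R catalyst should give the 3S carbinol (the only new stereocentre), while catecholborane leaves the dienoate and the isolated alkenes alone.

Step 11
Reactants: 16 2-(trimethylsilyl)ethyl (2E,4E,7S,10E,14E)-7-hydroxy-6,6,10,14-tetramethyl-16-[(2-methylpropanoyl)oxy]hexadeca-2,4,10,14-tetraenoate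
Product: 17 2-(trimethylsilyl)ethyl 3β-hydroxy-15-(isobutyryloxy)labda-6,13E-dien-17-oate (trans-fused; 5α-H, 8α-H, 9α-H, 10β-CH3)
Conditions: toluene (0.01 M), 2,6-di-tert-butyl-4-methylphenol (0.1 equiv), degassed, sealed tube, 200 °C
Reagents that add atoms: none
Why: On heating, the C5=C6–C7=C8 dienoate adds suprafacially across the C9=C10 alkene in a concerted [4+2] cycloaddition that forms C5–C10 and C8–C9; the closest known reaction type is the thermal type 1 intramolecular Diels–Alder reaction of 1,3,9-decatrienes with an unactivated dienophile. Ring B (C5–C10) closes as the cycloaddition ring itself, and ring A (C1–C5, C10) closes in the fused mode as the tether ring, through a chair-like C1–C4 tether, at the moment C5–C10 forms. The E geometry of C9=C10 sets the C10 methyl and the C9 side chain cis, the E,E diene sets the C8 ester cis to C4 (a centre that step 14 erases), and the trans fusion (5α-H, 10β-CH3) comes from the anti transition state in which the C6 and C9 arms are both equatorial on the tether chair. The absolute sense comes from the 3S carbinol, which sits equatorial on that chair (free of 1,3-diaxial contact with H1 and H5) only when the diene reaches the face that gives the natural series. The step therefore needs trans over cis fusion and one π-face: the competing cis arrays must carry the C6 or the C9 arm axial on the tether chair, the latter against the axial C4 methyl, and the gem-dimethyl group also favours the reactive fold. The quaternary C4 blocks 1,5-hydrogen shifts of the dienoate at 200 °C, and the possible adducts are diastereomers that can be separated at this carbinol stage.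

Step 12
Reactants: 17 2-(trimethylsilyl)ethyl 3β-hydroxy-15-(isobutyryloxy)labda-6,13E-dien-17-oate
Product: 18 2-(trimethylsilyl)ethyl 3β-[(1H-imidazol-1-ylcarbonothioyl)oxy]-15-(isobutyryloxy)labda-6,13E-dien-17-oate
Conditions: 1,1'-thiocarbonyldiimidazole (3 equiv), 4-(dimethylamino)pyridine (0.5 equiv), toluene, 90 °C
Reagents that add atoms: 1,1'-thiocarbonyldiimidazole, S=C(n1ccnc1)n1ccnc1
Why: O-Thioacylation of the hindered equatorial carbinol (first stage of the Barton–McCombie deoxygenation) is driven by excess reagent, nucleophilic catalysis and heat; no other hydroxyl is present.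

Step 13
Reactants: 18 2-(trimethylsilyl)ethyl 3β-[(1H-imidazol-1-ylcarbonothioyl)oxy]-15-(isobutyryloxy)labda-6,13E-dien-17-oate
Product: 19 2-(trimethylsilyl)ethyl 15-(isobutyryloxy)labda-6,13E-dien-17-oate (8α-H)
Conditions: Bu3SnH, 2,2'-azobis(2-methylpropionitrile) (0.3 equiv), toluene, 110 °C
Reagents that add atoms: none
Why: Barton–McCombie deoxygenation; Bu3Sn• adds to the thiocarbonyl sulfur, β-scission gives the secondary C3 radical, and hydrogen transfer from Bu3SnH leaves a CH2 group, the radical being held away from every alkene by the rigid trans-decalin.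

Step 14
Reactants: 19 2-(trimethylsilyl)ethyl 15-(isobutyryloxy)labda-6,13E-dien-17-oate
Product: 20 2-(trimethylsilyl)ethyl 15-(isobutyryloxy)labda-7,13E-dien-17-oate
Conditions: 1,8-diazabicyclo[5.4.0]undec-7-ene (2 equiv), toluene, 100 °C
Reagents that add atoms: none
Why: Base-mediated conjugation (1,3-prototropic shift through the extended ester enolate) moves the alkene to the trisubstituted, ester-conjugated C7=C8 position, the thermodynamic sink; C8 loses its stereocentre, and C9, whose hydrogen is not acidified by the ester, keeps its configuration.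

Step 15
Reactants: 20 2-(trimethylsilyl)ethyl 15-(isobutyryloxy)labda-7,13E-dien-17-oate
Product: 21 15-(isobutyryloxy)labda-7,13E-dien-17-oic acid (target, 5S,9R,10S)
Conditions: Bu4NF, THF, 0 °C → rt; then 0.5 M HCl
Reagents that add atoms: none
Why: Fluoride attacks silicon and the 2-(trimethylsilyl)ethyl ester fragments by β-elimination to the carboxylate, ethylene and Me3SiF, a non-hydrolytic cleavage that spares the isobutyrate; acid work-up gives the target.

**Compound list**

1 | geranyl isobutyrate, (2E)-3,7-dimethylocta-2,6-dien-1-yl 2-methylpropanoate | CC(C)=CCC/C(C)=C/COC(=O)C(C)C | starting material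
2 | (2E,6E)-8-hydroxy-3,7-dimethylocta-2,6-dien-1-yl 2-methylpropanoate | C/C(=C\CC/C(C)=C/COC(=O)C(C)C)CO | intermediate
3 | (2E,6E)-8-bromo-3,7-dimethylocta-2,6-dien-1-yl 2-methylpropanoate | C/C(=C\CC/C(C)=C/COC(=O)C(C)C)CBr | intermediate
4 | 4-hydroxy-3,3-dimethylbutan-2-one | CC(=O)C(C)(C)CO | starting material
5 | 4-[(tert-butyldimethylsilyl)oxy]-3,3-dimethylbutan-2-one | CC(=O)C(C)(C)CO[Si](C)(C)C(C)(C)C | intermediate
6 | lithium 4-[(tert-butyldimethylsilyl)oxy]-3,3-dimethylbut-1-en-2-olate (lithium enolate of 5) | [Li+].[O-]C(=C)C(C)(C)CO[Si](C)(C)C(C)(C)C | intermediate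
7 | (2E,6E)-12-[(tert-butyldimethylsilyl)oxy]-3,7,11,11-tetramethyl-10-oxododeca-2,6-dien-1-yl 2-methylpropanoate | C/C(=C\COC(=O)C(C)C)CC/C=C(\C)CCC(=O)C(C)(C)CO[Si](C)(C)C(C)(C)C | intermediate
8 | (2E,6E)-12-hydroxy-3,7,11,11-tetramethyl-10-oxododeca-2,6-dien-1-yl 2-methylpropanoate | C/C(=C\COC(=O)C(C)C)CC/C=C(\C)CCC(=O)C(C)(C)CO | intermediate
9 | (2E,6E)-3,7,11,11-tetramethyl-10,12-dioxododeca-2,6-dien-1-yl 2-methylpropanoate | C/C(=C\COC(=O)C(C)C)CC/C=C(\C)CCC(=O)C(C)(C)C=O | intermediate
10 | triethyl 4-phosphonocrotonate, ethyl (2E)-4-(diethoxyphosphoryl)but-2-enoate | CCOC(=O)/C=C/CP(=O)(OCC)OCC | starting material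
11 | (2E)-4-(diethoxyphosphoryl)but-2-enoic acid | CCOP(=O)(OCC)C/C=C/C(=O)O | intermediate
12 | 2-(trimethylsilyl)ethanol | C[Si](C)(C)CCO | starting material
13 | 2-(trimethylsilyl)ethyl (2E)-4-(diethoxyphosphoryl)but-2-enoate | CCOP(=O)(OCC)C/C=C/C(=O)OCC[Si](C)(C)C | intermediate
14 | lithium salt of the carbanion of 13 (lithiated phosphonate) | [Li+].CCOP(=O)(OCC)[CH-]/C=C/C(=O)OCC[Si](C)(C)C | intermediate
15 | 2-(trimethylsilyl)ethyl (2E,4E,10E,14E)-6,6,10,14-tetramethyl-16-[(2-methylpropanoyl)oxy]-7-oxohexadeca-2,4,10,14-tetraenoate | C/C(=C\COC(=O)C(C)C)CC/C=C(\C)CCC(=O)C(C)(C)/C=C/C=C/C(=O)OCC[Si](C)(C)C | intermediate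
16 | 2-(trimethylsilyl)ethyl (2E,4E,7S,10E,14E)-7-hydroxy-6,6,10,14-tetramethyl-16-[(2-methylpropanoyl)oxy]hexadeca-2,4,10,14-tetraenoate (3S in labdane numbering) | C/C(=C\COC(=O)C(C)C)CC/C=C(\C)CC[C@H](O)C(C)(C)/C=C/C=C/C(=O)OCC[Si](C)(C)C | intermediate
17 | 2-(trimethylsilyl)ethyl 3β-hydroxy-15-(isobutyryloxy)labda-6,13E-dien-17-oate (5α-H, 8α-H, 9α-H, 10β-CH3) | C/C(=C\COC(=O)C(C)C)CC[C@H]1[C@@H](C(=O)OCC[Si](C)(C)C)C=C[C@H]2C(C)(C)[C@@H](O)CC[C@]12C | intermediate
18 | 2-(trimethylsilyl)ethyl 3β-[(1H-imidazol-1-ylcarbonothioyl)oxy]-15-(isobutyryloxy)labda-6,13E-dien-17-oate | C/C(=C\COC(=O)C(C)C)CC[C@H]1[C@@H](C(=O)OCC[Si](C)(C)C)C=C[C@H]2C(C)(C)[C@@H](OC(=S)n3ccnc3)CC[C@]12C | intermediate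
19 | 2-(trimethylsilyl)ethyl 15-(isobutyryloxy)labda-6,13E-dien-17-oate (8α-H) | C/C(=C\COC(=O)C(C)C)CC[C@H]1[C@@H](C(=O)OCC[Si](C)(C)C)C=C[C@H]2C(C)(C)CCC[C@]12C | intermediate
20 | 2-(trimethylsilyl)ethyl 15-(isobutyryloxy)labda-7,13E-dien-17-oate | C/C(=C\COC(=O)C(C)C)CC[C@H]1C(C(=O)OCC[Si](C)(C)C)=CC[C@H]2C(C)(C)CCC[C@]12C | intermediate
21 | 15-(isobutyryloxy)labda-7,13E-dien-17-oic acid | C/C(=C\COC(=O)C(C)C)CC[C@H]1C(C(=O)O)=CC[C@H]2C(C)(C)CCC[C@]12C | target

**Count**

Total steps: 15. Longest linear sequence: 12 (steps 1, 2, 4, 5, 6, 9, 10, 11, 12, 13, 14, 15).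

**Steps most likely to fail**

Step 11. The cycloaddition may be slow, and material may leak to the cis-fused and wrong-face adducts, because a single homoallylic carbinol is only a modest conformational anchor (its equatorial preference next to the gem-dimethyl group is small at 200 °C). The fallback takes the absolute stereochemistry out of the cycloaddition. It sets out from 15: the achiral ketone is heated under the conditions of step 11, where only the trans/cis question remains, to give the racemic trans-fused adduct, 2-(trimethylsilyl)ethyl rac-15-(isobutyryloxy)-3-oxolabda-6,13E-dien-17-oate F1. F1 is then reduced with the oxazaborolidine and catecholborane of step 10, stopped near half conversion (kinetic resolution). The natural-series enantiomer is the matched one, since hydride from the α-face gives the equatorial 3β (3S) carbinol that the catalyst also prefers, and it is separated from unreduced ketone of the other series. The route is rejoined at 17, at the cost of at most half of F1.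

Step 4. Proton transfer between the product ketone and unreacted enolate may lead to double alkylation at C2, and the enolate may also attack the isobutyrate. The fallback uses a softer aza-enolate and sets out from 5 and 3. Ketone 5 is condensed with 1,1-dimethylhydrazine (cat. AcOH, EtOH, reflux) to the hydrazone, (E)-2-{4-[(tert-butyldimethylsilyl)oxy]-3,3-dimethylbutan-2-ylidene}-1,1-dimethylhydrazine F2. F2 is deprotonated with LiN(iPr)2 in THF at 0 °C and alkylated with 3 at −78 °C, which stops cleanly at monoalkylation, to give the N,N-dimethylhydrazone of 7, F3. Two-phase hydrolysis with aqueous oxalic acid and ether returns the ketone and rejoins the route at 7.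

Step 12. Thioacylation of the 3β-carbinol, which is flanked by the gem-dimethyl group, may stall, and forcing it may cause acyl transfer or elimination. The fallback deletes the oxygen through the ketone and sets out from 17. Dess–Martin oxidation gives 2-(trimethylsilyl)ethyl 15-(isobutyryloxy)-3-oxolabda-6,13E-dien-17-oate F4. Condensation with p-toluenesulfonylhydrazide (cat. acid, THF, 60 °C) gives its p-toluenesulfonylhydrazone F5. Reduction with catecholborane in CHCl3 at 0 °C, followed by NaOAc·3H2O at reflux (Caglioti-type reduction), leaves CH2 at C3 and rejoins the route at 19.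

**Further compounds**

F1 | step 11 | 2-(trimethylsilyl)ethyl rac-15-(isobutyryloxy)-3-oxolabda-6,13E-dien-17-oate (trans-fused, both enantiomers) | C/C(=C\COC(=O)C(C)C)CC[C@H]1[C@@H](C(=O)OCC[Si](C)(C)C)C=C[C@H]2C(C)(C)C(=O)CC[C@]12C.C/C(=C\COC(=O)C(C)C)CC[C@@H]1[C@H](C(=O)OCC[Si](C)(C)C)C=C[C@@H]2C(C)(C)C(=O)CC[C@@]12C
F2 | step 4 | (E)-2-{4-[(tert-butyldimethylsilyl)oxy]-3,3-dimethylbutan-2-ylidene}-1,1-dimethylhydrazine | C/C(=N\N(C)C)C(C)(C)CO[Si](C)(C)C(C)(C)C
F3 | step 4 | N,N-dimethylhydrazone of 7 | C/C(=C\COC(=O)C(C)C)CC/C=C(\C)CC/C(=N\N(C)C)C(C)(C)CO[Si](C)(C)C(C)(C)C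
F4 | step 12 | 2-(trimethylsilyl)ethyl 15-(isobutyryloxy)-3-oxolabda-6,13E-dien-17-oate (natural series) | C/C(=C\COC(=O)C(C)C)CC[C@H]1[C@@H](C(=O)OCC[Si](C)(C)C)C=C[C@H]2C(C)(C)C(=O)CC[C@]12C
F5 | step 12 | p-toluenesulfonylhydrazone of F4 | C/C(=C\COC(=O)C(C)C)CC[C@H]1[C@@H](C(=O)OCC[Si](C)(C)C)C=C[C@H]2C(C)(C)/C(=N/NS(=O)(=O)c3ccc(C)cc3)CC[C@]12C
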